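**Retrosynthetic overview**
- The target is opened by global MOM removal to a protected chalcone, whose aryl–C(=O) bond is cut to a ring A aryllithium and a Heck-made cinnamic Weinreb amide.
- The ring A–C4 bond is cut by a boron-to-carbon 1,2-aryl shift (non-pericyclic, with loss of N2) between a 4-diazo-oxane, made from the oxan-4-one sulfonylhydrazone, and a ring A boronic acid; this step sets C4.
- The oxane is the only ring that is built (all four benzene rings are bought intact): 6-endo oxa-Michael closure of an (S)-β-hydroxy enone gives the 2,6-cis-oxan-4-one.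
- The β-hydroxy enone comes from an asymmetric boron aldol of an aryl enone with a 3-arylpropanal, both made by Heck reactions of one MOM-protected 4-iodophenol (with methyl vinyl ketone and with allyl alcohol).
- The ring A boronic acid comes from resorcinol by MOM protection, C–H borylation/oxidation, O-methylation and directed lithiation/borylation.

Assumption: the SMILES is read as the all-cis (2S,4R,6S)-oxane carrying an (E)-enone; MOMCl, MeI, B2pin2, B(OMe)3, TsNHNH2 and (−)-Ipc2BCl are bought reagents.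

**Route**

Step 1
Reactants: 1 4-iodophenol
Product: 2 1-iodo-4-(methoxymethoxy)benzene
Conditions: NaH, MOMCl, DMF, 0 °C to rt
Reagents that add atoms: chloromethyl methyl ether (MOMCl), COCCl
Why: Williamson-type O-alkylation of the phenoxide gives an acetal-protected phenol that tolerates palladium, boron enolate, organolithium and carbonate/110 °C conditions and is removed at the end without protic acid.

Step 2
Reactants: 2 1-iodo-4-(methoxymethoxy)benzene; 3 prop-2-en-1-ol (allyl alcohol)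
Product: 4 3-[4-(methoxymethoxy)phenyl]propanal
Conditions: Pd(OAc)2 (3 mol %), NaHCO3, n-Bu4NCl, DMF, 45 °C
Reagents that add atoms: none
Why: Heck arylation of the allylic alcohol under Jeffery conditions, in which β-hydride elimination towards the carbinol releases an enol that tautomerises to the saturated aldehyde (Heck arylation–isomerisation).

Step 3
Reactants: 2 1-iodo-4-(methoxymethoxy)benzene; 5 but-3-en-2-one (methyl vinyl ketone)
Product: 6 (E)-4-[4-(methoxymethoxy)phenyl]but-3-en-2-one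
Conditions: Pd(OAc)2 (2 mol %), NaHCO3, n-Bu4NCl, DMF, 60 °C
Reagents that add atoms: none
Why: Mizoroki–Heck arylation of the electron-poor alkene at its terminal carbon followed by syn β-hydride elimination gives only the (E)-enone.

Step 4
Reactants: 6 (E)-4-[4-(methoxymethoxy)phenyl]but-3-en-2-one; 4 3-[4-(methoxymethoxy)phenyl]propanal
Product: 9 (S,E)-5-hydroxy-1,7-bis[4-(methoxymethoxy)phenyl]hept-1-en-3-one, via boron dienolate 7 (not isolated), via boron aldolate 8 (not isolated)
Conditions: (−)-Ipc2BCl, Et3N, Et2O, 0 °C; then 4, −78 to −20 °C; then H2O2, pH 7 buffer, MeOH, 0 °C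
Reagents that add atoms: none
Why: Paterson-type asymmetric boron aldol, in which the diisopinocampheylboron dienolate of the methyl ketone (ligands from (+)-α-pinene) adds through a cyclic transition state to the Re face of the unbranched aldehyde and so sets the (S)-carbinol that becomes C6, typically in about 75–85 % ee, which is raised by recrystallisation after the next step.

Step 5
Reactants: 9 (S,E)-5-hydroxy-1,7-bis[4-(methoxymethoxy)phenyl]hept-1-en-3-one
Product: 10 (2S,6S)-2-[4-(methoxymethoxy)phenyl]-6-{2-[4-(methoxymethoxy)phenyl]ethyl}oxan-4-one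
Conditions: (1S)-(+)-10-camphorsulfonic acid (20 mol %), CH2Cl2, rt
Reagents that add atoms: none
Why: Reversible acid-catalysed 6-endo oxa-Michael addition of the secondary alcohol to the aryl enone under thermodynamic control puts both substituents equatorial, so the existing (S)-carbinol fixes the new C2 centre as (S) (2,6-cis), and the aryl MOM ethers tolerate the anhydrous weak acid.

Step 6
Reactants: 11 benzene-1,3-diol (resorcinol)
Product: 12 1,3-bis(methoxymethoxy)benzene
Conditions: NaH, MOMCl, DMF, 0 °C to rt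
Reagents that add atoms: chloromethyl methyl ether (MOMCl), COCCl
Why: Double Williamson O-alkylation, giving MOM ethers that later direct the ring metalations.

Step 7
Reactants: 12 1,3-bis(methoxymethoxy)benzene
Product: 14 3,5-bis(methoxymethoxy)phenol, via arylboronate ester 13 (not isolated)
Conditions: B2pin2 (0.6 equiv), [Ir(OMe)(C8H12)]2 (1.5 mol %), 4,4′-di-tert-butyl-2,2′-bipyridine (3 mol %), THF, 80 °C; then H2O2, NaOH, THF/H2O, 0 °C
Reagents that add atoms: hydrogen peroxide, OO
Why: Sterically controlled iridium-catalysed C–H borylation of a 1,3-disubstituted arene goes to the 5-position, meta to both ethers, and the C–B bond is oxidised in the same pot (one-pot C–H borylation/oxidation).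

Step 8
Reactants: 14 3,5-bis(methoxymethoxy)phenol
Product: 15 1-methoxy-3,5-bis(methoxymethoxy)benzene
Conditions: MeI, K2CO3, acetone, reflux
Reagents that add atoms: iodomethane, CI
Why: Williamson O-methylation of the only free phenol.

Step 9
Reactants: 15 1-methoxy-3,5-bis(methoxymethoxy)benzene
Product: 18 [4-methoxy-2,6-bis(methoxymethoxy)phenyl]boronic acid, via aryllithium 16 (not isolated), via lithium aryltrimethoxyborate 17 (not isolated)
Conditions: n-BuLi, THF, 0 °C; then B(OMe)3, −78 °C to rt; then aq NH4Cl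
Reagents that add atoms: trimethyl borate, COB(OC)OC; water, O
Why: Directed ortho-metalation removes the proton flanked by the two chelating MOM ethers much faster than those next to the methoxy group, and the aryllithium is trapped by the borate and hydrolysed (lithiation–borylation).

Step 10
Reactants: 10 (2S,6S)-2-[4-(methoxymethoxy)phenyl]-6-{2-[4-(methoxymethoxy)phenyl]ethyl}oxan-4-one; 18 [4-methoxy-2,6-bis(methoxymethoxy)phenyl]boronic acid
Product: 22 (2S,4R,6S)-4-[4-methoxy-2,6-bis(methoxymethoxy)phenyl]-2-[4-(methoxymethoxy)phenyl]-6-{2-[4-(methoxymethoxy)phenyl]ethyl}oxane, via tosylhydrazone 19 (not isolated), via 4-diazooxane 20 (not isolated), via tertiary boronic acid 21 (not isolated)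
Conditions: TsNHNH2, 1,4-dioxane, 80 °C; then 18 (2.5 equiv), K2CO3, 110 °C
Reagents that add atoms: none
Why: Proposed new method: a stereocontrolled 1,2-aryl shift from boron to carbon on a cyclic diazoalkane, in which Bamford–Stevens loss of sulfinate from 19 gives the non-stabilised diazo compound 20, its nucleophilic carbon binds the Lewis-acidic boron of 18 from the equatorial direction (the bulky di-ortho-substituted arylboron avoids the axial hydrogens at C2 and C6), the electron-rich aryl group then migrates from boron to C4 with loss of N2 and inversion (anti to the axial diazonium) so that aryl is equatorial and boron axial in 21, and retentive protodeboronation of this crowded tertiary benzylic boronic acid leaves the all-cis (4R) product; the closest known reaction type is the metal-free reductive coupling of ketone sulfonylhydrazones with boronic acids (a 1,2-metallate rearrangement), which has not been shown as a diastereoselective entry to 2,4,6-trisubstituted oxanes or with a 2,6-dioxygenated arylboronic acid.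

Step 11
Reactants: 2 1-iodo-4-(methoxymethoxy)benzene; 23 N-methoxy-N-methylprop-2-enamide
Product: 24 (E)-N-methoxy-3-[4-(methoxymethoxy)phenyl]-N-methylprop-2-enamide
Conditions: Pd(OAc)2 (2 mol %), NaHCO3, n-Bu4NCl, DMF, 80 °C
Reagents that add atoms: none
Why: Mizoroki–Heck arylation of the acrylamide gives the (E)-cinnamic Weinreb amide directly.

Step 12
Reactants: 22 (2S,4R,6S)-4-[4-methoxy-2,6-bis(methoxymethoxy)phenyl]-2-[4-(methoxymethoxy)phenyl]-6-{2-[4-(methoxymethoxy)phenyl]ethyl}oxane; 24 (E)-N-methoxy-3-[4-(methoxymethoxy)phenyl]-N-methylprop-2-enamide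
Product: 27 (E)-1-{6-methoxy-2,4-bis(methoxymethoxy)-3-[(2S,4R,6S)-2-[4-(methoxymethoxy)phenyl]-6-{2-[4-(methoxymethoxy)phenyl]ethyl}oxan-4-yl]phenyl}-3-[4-(methoxymethoxy)phenyl]prop-2-en-1-one, via aryllithium 25 (not isolated), via lithium hemiaminal adduct 26 (not isolated)
Conditions: n-BuLi (1.15 equiv), THF, −10 °C; then 24, −78 to −20 °C; then aq NH4Cl
Reagents that add atoms: none
Why: Directed ortho-metalation at one of the two equivalent ring A positions flanked by a MOM ether and the methoxy group (the only doubly activated C–H left; no diamine additive, so the benzylic C2–H stays untouched) is followed by 1,2-addition to the Weinreb amide, whose chelated adduct prevents over-addition and collapses to the (E)-chalcone on work-up (Weinreb ketone synthesis).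

Step 13
Reactants: 27 (E)-1-{6-methoxy-2,4-bis(methoxymethoxy)-3-[(2S,4R,6S)-2-[4-(methoxymethoxy)phenyl]-6-{2-[4-(methoxymethoxy)phenyl]ethyl}oxan-4-yl]phenyl}-3-[4-(methoxymethoxy)phenyl]prop-2-en-1-one
Product: 29 (E)-1-{2,4-dihydroxy-3-[(2S,4R,6S)-2-(4-hydroxyphenyl)-6-[2-(4-hydroxyphenyl)ethyl]oxan-4-yl]-6-methoxyphenyl}-3-(4-hydroxyphenyl)prop-2-en-1-one, via pentakis(trimethylsilyl) ether 28 (not isolated)
Conditions: TMSOTf, 2,2′-bipyridyl, CH3CN, 0 °C to rt; then H2O, NaHCO3
Reagents that add atoms: none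
Why: Bipyridyl-buffered silyl triflate cleavage of aryl MOM ethers (acetal exchange to aryl silyl ethers that hydrolyse on work-up) removes all five groups without protic acid, so the acid-labile 4-hydroxybenzylic oxane ether, the three stereocentres and the (E)-2′-hydroxychalcone are left intact.

**Compound list**

1 | 4-iodophenol | Oc1ccc(I)cc1 | starting material
2 | 1-iodo-4-(methoxymethoxy)benzene | COCOc1ccc(I)cc1 | intermediate
3 | prop-2-en-1-ol (allyl alcohol) | OCC=C | starting material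
4 | 3-[4-(methoxymethoxy)phenyl]propanal | COCOc1ccc(CCC=O)cc1 | intermediate
5 | but-3-en-2-one (methyl vinyl ketone) | CC(=O)C=C | starting material
6 | (E)-4-[4-(methoxymethoxy)phenyl]but-3-en-2-one | COCOc1ccc(/C=C/C(C)=O)cc1 | intermediate
7 | bis[(1R,2S,3R,5R)-isopinocampheyl]boron dienolate of 6, (E)-{4-[4-(methoxymethoxy)phenyl]buta-1,3-dien-2-yl}oxy-borane | C=C(OB([C@@H]1C[C@@H]2C[C@H]([C@H]1C)C2(C)C)[C@@H]1C[C@@H]2C[C@H]([C@H]1C)C2(C)C)/C=C/c1ccc(OCOC)cc1 | intermediate
8 | bis(isopinocampheyl)boron aldolate of 9 (B–O bond at the (5S)-oxygen) | COCOc1ccc(CC[C@H](OB([C@@H]2C[C@@H]3C[C@H]([C@H]2C)C3(C)C)[C@@H]2C[C@@H]3C[C@H]([C@H]2C)C3(C)C)CC(=O)/C=C/c2ccc(OCOC)cc2)cc1 | intermediate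
9 | (S,E)-5-hydroxy-1,7-bis[4-(methoxymethoxy)phenyl]hept-1-en-3-one | COCOc1ccc(CC[C@H](O)CC(=O)/C=C/c2ccc(OCOC)cc2)cc1 | intermediate
10 | (2S,6S)-2-[4-(methoxymethoxy)phenyl]-6-{2-[4-(methoxymethoxy)phenyl]ethyl}oxan-4-one | O=C1C[C@H](CCc2ccc(OCOC)cc2)O[C@H](c2ccc(OCOC)cc2)C1 | intermediate
11 | benzene-1,3-diol (resorcinol) | Oc1cccc(O)c1 | starting material
12 | 1,3-bis(methoxymethoxy)benzene | COCOc1cccc(OCOC)c1 | intermediate
13 | 2-[3,5-bis(methoxymethoxy)phenyl]-4,4,5,5-tetramethyl-1,3,2-dioxaborolane | COCOc1cc(OCOC)cc(c1)B1OC(C)(C)C(C)(C)O1 | intermediate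
14 | 3,5-bis(methoxymethoxy)phenol | COCOc1cc(O)cc(OCOC)c1 | intermediate
15 | 1-methoxy-3,5-bis(methoxymethoxy)benzene | COCOc1cc(OC)cc(OCOC)c1 | intermediate
16 | [4-methoxy-2,6-bis(methoxymethoxy)phenyl]lithium | COCOc1cc(OC)cc(OCOC)c1[Li] | intermediate
17 | lithium trimethoxy[4-methoxy-2,6-bis(methoxymethoxy)phenyl]borate | [Li+].COCOc1cc(OC)cc(OCOC)c1[B-](OC)(OC)OC | intermediate
18 | [4-methoxy-2,6-bis(methoxymethoxy)phenyl]boronic acid | COCOc1cc(OC)cc(OCOC)c1B(O)O | intermediate
19 | N′-{(2S,6S)-2-[4-(methoxymethoxy)phenyl]-6-{2-[4-(methoxymethoxy)phenyl]ethyl}oxan-4-ylidene}-4-methylbenzenesulfonohydrazide | Cc1ccc(cc1)S(=O)(=O)NN=C1C[C@H](CCc2ccc(OCOC)cc2)O[C@H](c2ccc(OCOC)cc2)C1 | intermediate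
20 | (2S,6S)-4-diazo-2-[4-(methoxymethoxy)phenyl]-6-{2-[4-(methoxymethoxy)phenyl]ethyl}oxane | [N-]=[N+]=C1C[C@H](CCc2ccc(OCOC)cc2)O[C@H](c2ccc(OCOC)cc2)C1 | intermediate
21 | {(2S,4R,6S)-4-[4-methoxy-2,6-bis(methoxymethoxy)phenyl]-2-[4-(methoxymethoxy)phenyl]-6-{2-[4-(methoxymethoxy)phenyl]ethyl}oxan-4-yl}boronic acid (aryl equatorial, boron axial) | COc1cc(OCOC)c([C@]2(B(O)O)C[C@H](CCc3ccc(OCOC)cc3)O[C@H](c3ccc(OCOC)cc3)C2)c(OCOC)c1 | intermediate
22 | (2S,4R,6S)-4-[4-methoxy-2,6-bis(methoxymethoxy)phenyl]-2-[4-(methoxymethoxy)phenyl]-6-{2-[4-(methoxymethoxy)phenyl]ethyl}oxane | COc1cc(OCOC)c([C@@H]2C[C@H](CCc3ccc(OCOC)cc3)O[C@H](c3ccc(OCOC)cc3)C2)c(OCOC)c1 | intermediate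
23 | N-methoxy-N-methylprop-2-enamide | C=CC(=O)N(C)OC | starting material
24 | (E)-N-methoxy-3-[4-(methoxymethoxy)phenyl]-N-methylprop-2-enamide | COCOc1ccc(/C=C/C(=O)N(C)OC)cc1 | intermediate
25 | {6-methoxy-2,4-bis(methoxymethoxy)-3-[(2S,4R,6S)-2-[4-(methoxymethoxy)phenyl]-6-{2-[4-(methoxymethoxy)phenyl]ethyl}oxan-4-yl]phenyl}lithium | COc1cc(OCOC)c([C@@H]2C[C@H](CCc3ccc(OCOC)cc3)O[C@H](c3ccc(OCOC)cc3)C2)c(OCOC)c1[Li] | intermediate
26 | lithium (E)-1-[methoxy(methyl)amino]-1-{6-methoxy-2,4-bis(methoxymethoxy)-3-[(2S,4R,6S)-oxan-4-yl unit of 22]phenyl}-3-[4-(methoxymethoxy)phenyl]prop-2-en-1-olate (both epimers at the new carbon) | COc1cc(OCOC)c([C@@H]2C[C@H](CCc3ccc(OCOC)cc3)O[C@H](c3ccc(OCOC)cc3)C2)c(OCOC)c1C(O[Li])(N(C)OC)/C=C/c1ccc(OCOC)cc1 | intermediate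
27 | (E)-1-{6-methoxy-2,4-bis(methoxymethoxy)-3-[(2S,4R,6S)-2-[4-(methoxymethoxy)phenyl]-6-{2-[4-(methoxymethoxy)phenyl]ethyl}oxan-4-yl]phenyl}-3-[4-(methoxymethoxy)phenyl]prop-2-en-1-one | COc1cc(OCOC)c([C@@H]2C[C@H](CCc3ccc(OCOC)cc3)O[C@H](c3ccc(OCOC)cc3)C2)c(OCOC)c1C(=O)/C=C/c1ccc(OCOC)cc1 | intermediate
28 | pentakis(trimethylsilyl) ether of 29 | COc1cc(O[Si](C)(C)C)c([C@@H]2C[C@H](CCc3ccc(O[Si](C)(C)C)cc3)O[C@H](c3ccc(O[Si](C)(C)C)cc3)C2)c(O[Si](C)(C)C)c1C(=O)/C=C/c1ccc(O[Si](C)(C)C)cc1 | intermediate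
29 | (E)-1-{2,4-dihydroxy-3-[(2S,4R,6S)-2-(4-hydroxyphenyl)-6-[2-(4-hydroxyphenyl)ethyl]oxan-4-yl]-6-methoxyphenyl}-3-(4-hydroxyphenyl)prop-2-en-1-one | COc1cc(O)c([C@@H]2C[C@H](CCc3ccc(O)cc3)O[C@H](c3ccc(O)cc3)C2)c(O)c1C(=O)/C=C/c1ccc(O)cc1 | target

**Step count**

Total steps: 13. Longest linear sequence: 7 steps (1, 3, 4, 5, 10, 12, 13; the ring A branch 6, 7, 8, 9, 10, 12, 13 is equally long).

**Three steps most likely to fail**

Step 4 (enantioselectivity). Methyl-ketone boron aldols with this ligand often stop near 75–85 % ee, so enantiopurity rests on a recrystallisation. The fallback sets out from 6 and 4 and returns at 9. It gives up the chiral boron enolate for a catalytic, open-transition-state addition of a preformed enol silane. Enone 6 is silylated (TMSOTf, Et3N, CH2Cl2, 0 °C) to (E)-trimethyl({4-[4-(methoxymethoxy)phenyl]buta-1,3-dien-2-yl}oxy)silane F1. A catalytic enantioselective Mukaiyama aldol addition of F1 to 4 follows (20 mol % of the oxazaborolidinone made from N-tosyl-(S)-tryptophan and n-butylboronic acid, EtCN, −78 °C). The facial sense of this catalyst is to be confirmed on a first run; the antipodal catalyst is used if the sign is wrong. The adduct is (S,E)-1,7-bis[4-(methoxymethoxy)phenyl]-5-[(trimethylsilyl)oxy]hept-1-en-3-one F2, and brief aqueous citric acid/THF frees 9.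

Step 10 (the new step). The risks are protodeboronation of the di-ortho-oxygenated boronic acid 18 before it meets the diazo compound, slow boron–carbon bond formation at the crowded boron, and incomplete facial control or non-retentive protodeboronation at C4. The fallback uses known chemistry only; it sets out from ketone 10 and aryllithium 16 (made from 15 as in step 9) and returns at 22. Transmetalation of 16 with CeCl3 (THF, −78 °C) gives the non-basic [4-methoxy-2,6-bis(methoxymethoxy)phenyl]cerium dichloride F3. F3 adds to 10 without enolisation to give (2S,6S)-4-[4-methoxy-2,6-bis(methoxymethoxy)phenyl]-2-[4-(methoxymethoxy)phenyl]-6-{2-[4-(methoxymethoxy)phenyl]ethyl}oxan-4-ol F4. Dehydration with the Burgess reagent (toluene, 60 °C) gives (2S,6S)-4-[4-methoxy-2,6-bis(methoxymethoxy)phenyl]-2-[4-(methoxymethoxy)phenyl]-6-{2-[4-(methoxymethoxy)phenyl]ethyl}-3,6-dihydro-2H-pyran F5 together with its ring-olefin isomer (2S,6S)-4-[4-methoxy-2,6-bis(methoxymethoxy)phenyl]-6-[4-(methoxymethoxy)phenyl]-2-{2-[4-(methoxymethoxy)phenyl]ethyl}-3,6-dihydro-2H-pyran F6. Radical hydrogen-atom-transfer hydrogenation of the mixture (Mn(dpm)3, tris(2,2,6,6-tetramethylheptane-3,5-dionato)manganese, PhSiH3, t-BuOOH, i-PrOH, rt) is under thermodynamic control and delivers the all-equatorial isomer 22.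

Step 12 (ring A metalation and acylation). The risks are competing lithiation next to the single MOM ethers of the other rings or at the benzylic C2–H, and sluggish or conjugate addition of the hindered aryllithium to the unsaturated Weinreb amide. The fallback sets out from 22 and 24 and returns at 27. NBS (1.0 equiv, CH3CN, 0 °C) brominates only the trioxygenated ring A and gives (2S,4R,6S)-4-[3-bromo-4-methoxy-2,6-bis(methoxymethoxy)phenyl]-2-[4-(methoxymethoxy)phenyl]-6-{2-[4-(methoxymethoxy)phenyl]ethyl}oxane F7. Separately, i-Bu2AlH (THF, −78 °C) reduces 24 to (E)-3-[4-(methoxymethoxy)phenyl]prop-2-enal F8. Bromine–lithium exchange on F7 (n-BuLi, THF, −78 °C) gives 25 with no deprotonation-selectivity question. Its 1,2-addition to the more electrophilic aldehyde F8 gives (E)-1-{6-methoxy-2,4-bis(methoxymethoxy)-3-[(2S,4R,6S)-2-[4-(methoxymethoxy)phenyl]-6-{2-[4-(methoxymethoxy)phenyl]ethyl}oxan-4-yl]phenyl}-3-[4-(methoxymethoxy)phenyl]prop-2-en-1-ol F9. MnO2 (CH2Cl2, rt) oxidises this doubly activated alcohol to 27.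

**Further compounds**

F1 | step 4 | (E)-trimethyl({4-[4-(methoxymethoxy)phenyl]buta-1,3-dien-2-yl}oxy)silane | C=C(O[Si](C)(C)C)/C=C/c1ccc(OCOC)cc1
F2 | step 4 | (S,E)-1,7-bis[4-(methoxymethoxy)phenyl]-5-[(trimethylsilyl)oxy]hept-1-en-3-one | COCOc1ccc(CC[C@H](O[Si](C)(C)C)CC(=O)/C=C/c2ccc(OCOC)cc2)cc1
F3 | step 10 | [4-methoxy-2,6-bis(methoxymethoxy)phenyl]cerium dichloride | COCOc1cc(OC)cc(OCOC)c1[Ce](Cl)Cl
F4 | step 10 | (2S,6S)-4-[4-methoxy-2,6-bis(methoxymethoxy)phenyl]-2-[4-(methoxymethoxy)phenyl]-6-{2-[4-(methoxymethoxy)phenyl]ethyl}oxan-4-ol | COc1cc(OCOC)c(C2(O)C[C@H](CCc3ccc(OCOC)cc3)O[C@H](c3ccc(OCOC)cc3)C2)c(OCOC)c1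
F5 | step 10 | (2S,6S)-4-[4-methoxy-2,6-bis(methoxymethoxy)phenyl]-2-[4-(methoxymethoxy)phenyl]-6-{2-[4-(methoxymethoxy)phenyl]ethyl}-3,6-dihydro-2H-pyran | COc1cc(OCOC)c(C2=C[C@H](CCc3ccc(OCOC)cc3)O[C@H](c3ccc(OCOC)cc3)C2)c(OCOC)c1
F6 | step 10 | (2S,6S)-4-[4-methoxy-2,6-bis(methoxymethoxy)phenyl]-6-[4-(methoxymethoxy)phenyl]-2-{2-[4-(methoxymethoxy)phenyl]ethyl}-3,6-dihydro-2H-pyran | COc1cc(OCOC)c(C2=C[C@@H](c3ccc(OCOC)cc3)O[C@@H](CCc3ccc(OCOC)cc3)C2)c(OCOC)c1
F7 | step 12 | (2S,4R,6S)-4-[3-bromo-4-methoxy-2,6-bis(methoxymethoxy)phenyl]-2-[4-(methoxymethoxy)phenyl]-6-{2-[4-(methoxymethoxy)phenyl]ethyl}oxane | COc1cc(OCOC)c([C@@H]2C[C@H](CCc3ccc(OCOC)cc3)O[C@H](c3ccc(OCOC)cc3)C2)c(OCOC)c1Br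
F8 | step 12 | (E)-3-[4-(methoxymethoxy)phenyl]prop-2-enal | COCOc1ccc(/C=C/C=O)cc1
F9 | step 12 | (E)-1-{6-methoxy-2,4-bis(methoxymethoxy)-3-[(2S,4R,6S)-2-[4-(methoxymethoxy)phenyl]-6-{2-[4-(methoxymethoxy)phenyl]ethyl}oxan-4-yl]phenyl}-3-[4-(methoxymethoxy)phenyl]prop-2-en-1-ol | COc1cc(OCOC)c([C@@H]2C[C@H](CCc3ccc(OCOC)cc3)O[C@H](c3ccc(OCOC)cc3)C2)c(OCOC)c1C(O)/C=C/c1ccc(OCOC)cc1
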